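**Retrosynthetic overview**
1. 35 ⇐ 34 ⇐ 30: the C8(17) methylene is made last, by oxidising the C17 methyl of a labd-7-ene and transposing the alkene reductively; C19 stays a fluoride-labile ester and the C15 acetate arrives with the side chain.
2. 30 ⇐ 24 + 28: C11–C12 by hydroboration and alkyl–alkyl Suzuki coupling (sets C9); bromide 28 carries C13 from (R)-methylsuccinic acid.
3. 24 ⇐ 12: the C4 exocyclic methylene becomes the axial C19 acid and the equatorial C18 methyl (hydroboration, aldehyde methylation, oxidation); the C9 oxygen becomes the C9 methylene.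
4. 12 ⇐ 11 ⇐ (R)-carvone: ring B is the carvone ring, present from step 1; ring A is closed second, by the carbonyl-ene C2–C3 bond. Aldehyde 11 comes from two α′-alkylations (C20 methyl, then the C1–C2 arm), reduction and silylation.
5. The plan rests on C5: its α-hydrogen, the methyl-bearing C4 on one side and C6 on the other are the stereocentre, the isopropenyl group and the ring CH2 of (R)-carvone, whose enone (C9, C8 with C17, C7) completes ring B.

Key step: step 7

Remark (assumption): labdane numbering and α/β descriptors (β = face of the C10 methyl, C20) are used for the ring-fused intermediates. The C2 carbinol of 12–14 is drawn as the 2β epimer expected from the cyclic transition state; this differs from the 2α alternative only at a centre that is removed in step 9.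

**Route**

Step 1
Reactants: 1 (R)-carvone; 2 iodomethane
Product: 4 trans-6-methylcarvone (5R,6S)-2,6-dimethyl-5-(prop-1-en-2-yl)cyclohex-2-en-1-one, via lithium dienolate 3 (not isolated)
Conditions: LiN(iPr)2, THF, −78 °C; then 2, −78 → 0 °C
Reagents that add atoms: none
Why: Kinetic deprotonation of the enone at C6 (α′) gives the cross-conjugated lithium dienolate, which is C-methylated mainly trans to the isopropenyl group (kinetic enolate alkylation); the new centre is planarised again in step 2, so its configuration does not matter.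

Step 2
Reactants: 4 trans-6-methylcarvone; 5 tert-butyl bromoacetate
Product: 7 tert-butyl 2-[(1S,6S)-1,3-dimethyl-2-oxo-6-(prop-1-en-2-yl)cyclohex-3-en-1-yl]acetate, via lithium enolate 6 (not isolated)
Conditions: LiN(iPr)2, THF, −78 °C; then 5, DMPU, −78 → −20 °C
Reagents that add atoms: none
Why: The tetrasubstituted lithium enolate is alkylated on the face opposite the neighbouring isopropenyl group, so the acetate arm ends trans and the methyl (later C20) cis to it, which sets C10 relative to C5 (diastereoselective enolate alkylation with an α-bromo ester).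

Step 3
Reactants: 7 keto ester
Product: 8 tert-butyl 2-[(1S,2S,6S)-2-hydroxy-1,3-dimethyl-6-(prop-1-en-2-yl)cyclohex-3-en-1-yl]acetate (9β-alcohol, cis to the C10 methyl)
Conditions: NaBH4, CeCl3·7H2O, MeOH, −20 → 0 °C
Reagents that add atoms: none
Why: Luche reduction should give 1,2-reduction of the hindered enone only, hydride entering axially on the face away from the axial C10 methyl to give the pseudo-equatorial 9β-alcohol (the cis-carveol pattern); the tert-butyl ester is untouched and this centre is removed again in step 14.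

Step 4
Reactants: 8 hydroxy ester
Product: 9 tert-butyl 2-[(1S,2S,6S)-2-[(tert-butyldimethylsilyl)oxy]-1,3-dimethyl-6-(prop-1-en-2-yl)cyclohex-3-en-1-yl]acetate
Conditions: TBSOTf, 2,6-lutidine, CH2Cl2, −78 → 0 °C
Reagents that add atoms: tert-butyldimethylsilyl triflate, CC(C)(C)[Si](C)(C)OS(=O)(=O)C(F)(F)F
Why: A silyl triflate with a hindered pyridine base silylates the crowded secondary allylic alcohol at low temperature and leaves the tert-butyl ester alone (silyl ether protection).

Step 5
Reactants: 9 silyl ether ester
Product: 10 2-[(1S,2S,6S)-2-[(tert-butyldimethylsilyl)oxy]-1,3-dimethyl-6-(prop-1-en-2-yl)cyclohex-3-en-1-yl]ethan-1-ol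
Conditions: LiAlH4, THF, 0 °C → rt
Reagents that add atoms: none
Why: LiAlH4 reduces the tert-butyl ester to the primary alcohol while the silyl ether and both alkenes are inert (hydride reduction of an ester).

Step 6
Reactants: 10 primary alcohol
Product: 11 2-[(1S,2S,6S)-2-[(tert-butyldimethylsilyl)oxy]-1,3-dimethyl-6-(prop-1-en-2-yl)cyclohex-3-en-1-yl]acetaldehyde
Conditions: Dess–Martin periodinane, NaHCO3, CH2Cl2, rt
Reagents that add atoms: none
Why: Buffered Dess–Martin oxidation gives the aldehyde without over-oxidation; its β-carbon is quaternary, so there is no centre to epimerise (alcohol oxidation).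

Step 7
Reactants: 11 aldehyde
Product: 12 9β-[(tert-butyldimethylsilyl)oxy]-11,12,13,14,15,16,18-heptanorlabda-4(19),7-dien-2β-ol (trans-fused bicycle with C4 exocyclic methylene and axial C2 alcohol)
Conditions: Me2AlCl (1.5 equiv), CH2Cl2, −78 → −20 °C; aq. KNaC4H4O6
Reagents that add atoms: none
Why: Me2AlCl activates the aldehyde, the terminal carbon of the isopropenyl group (C3) attacks the carbonyl carbon (C2) and a hydrogen of the isopropenyl methyl passes to oxygen through a six-membered ene transition state, after which the aluminium alkoxide loses methane so that no protic acid remains to move the new alkene. The closest known reaction is the Me2AlCl-promoted intramolecular carbonyl-ene cyclisation of 5-methylhex-5-enals to 3-methylenecyclohexanols (type 2, ene unit tethered through its central carbon). Ring A closes as a six-membered carbocycle, exo at the carbonyl and with both alkene carbons taken into the ring, through a chair in which the C10–C1 and C5–C4 bonds are both equatorial on ring B, so the trans ring fusion already fixed by C5 (carvone) and C10 (step 2) is carried over unchanged. The one new stereocentre, C2, is set by the transition-state geometry: oxygen must lie gauche to C4 to reach the methyl hydrogen, which puts it axial on the forming chair and should give the 2β alcohol (any 2α epimer converges in step 9). The step needs hydrogen transfer from the methyl group and not from C5–H, and attack on the isopropenyl group and not on the C7=C8 alkene; C5–H lies inside the tether and cannot reach the oxygen, and the ring alkene could be reached only if the equatorial CH2CHO arm turned axial to form a bridged ring.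

Step 8
Reactants: 12 bicyclic alcohol; 2 iodomethane
Product: 14 O-[9β-(tert-butyldimethylsilyloxy)-11,12,13,14,15,16,18-heptanorlabda-4(19),7-dien-2β-yl] S-methyl dithiocarbonate, via sodium xanthate 13 (not isolated)
Conditions: NaH, CS2, imidazole (cat.), THF, 0 °C → rt; then 2
Reagents that add atoms: carbon disulfide, S=C=S
Why: The alkoxide adds to CS2 and the dithiocarbonate salt is S-methylated, a sequence that works on hindered secondary alcohols (xanthate formation).

Step 9
Reactants: 14 xanthate
Product: 15 9β-[(tert-butyldimethylsilyl)oxy]-11,12,13,14,15,16,18-heptanorlabda-4(19),7-diene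
Conditions: Bu3SnH, AIBN (cat.), toluene, 100 °C
Reagents that add atoms: none
Why: Barton–McCombie deoxygenation: the stannyl radical adds to the thiocarbonyl group, the C2–O bond fragments and the secondary C2 radical should be reduced by Bu3SnH faster than it can attack the homoallylic C4 methylene; the C2 stereocentre is thereby removed.

Step 10
Reactants: 15 diene
Product: 17 9β-[(tert-butyldimethylsilyl)oxy]-11,12,13,14,15,16,18-heptanorlabd-7-en-19-ol (4α-H), via B-alkyl-9-BBN 16 (not isolated)
Conditions: 9-BBN, THF, 0 °C → rt; then NaOH, H2O2, 0 °C → rt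
Reagents that add atoms: hydrogen peroxide, OO
Why: 9-BBN hydroborates the 1,1-disubstituted exocyclic alkene far faster than the trisubstituted ring alkene and places boron on the terminal carbon, and oxidation gives the primary alcohol (hydroboration–oxidation); the C4 configuration expected from α-face attack is irrelevant because C4 is enolised in step 12.

Step 11
Reactants: 17 primary alcohol
Product: 18 9β-[(tert-butyldimethylsilyl)oxy]-11,12,13,14,15,16,18-heptanorlabd-7-en-19-al (4α-H)
Conditions: Dess–Martin periodinane, NaHCO3, CH2Cl2, rt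
Reagents that add atoms: none
Why: Mild oxidation of the primary alcohol to the aldehyde; silyl ether and alkene are inert (Dess–Martin oxidation).

Step 12
Reactants: 18 aldehyde; 2 iodomethane
Product: 20 9β-[(tert-butyldimethylsilyl)oxy]-11,12,13,14,15,16-hexanorlabd-7-en-19-al (C18 methyl equatorial and C19 formyl axial), via potassium enolate 19 (not isolated)
Conditions: KOtBu, THF, 0 °C; then 2, 0 °C → rt
Reagents that add atoms: none
Why: The exocyclic potassium enolate is C-methylated from the equatorial α face, away from the 1,3-diaxial C10 methyl, so the new methyl (C18) is equatorial and the formyl group (C19) axial, which sets C4 (aldehyde enolate alkylation).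

Step 13
Reactants: 20 silyl ether aldehyde
Product: 21 9β-hydroxy-11,12,13,14,15,16-hexanorlabd-7-en-19-al
Conditions: Bu4NF, THF, rt → 45 °C
Reagents that add atoms: none
Why: Fluoride cleaves the hindered secondary silyl ether; the aldehyde has no α-hydrogen and tolerates the basic fluoride (desilylation).

Step 14
Reactants: 21 hydroxy aldehyde
Product: 22 9-oxo-11,12,13,14,15,16-hexanorlabd-7-en-19-oic acid
Conditions: CrO3, H2SO4, H2O, acetone, 0 °C
Reagents that add atoms: water, O
Why: Jones oxidation converts the allylic alcohol into the enone and, through its hydrate, the neopentyl aldehyde into the carboxylic acid in one operation; the trisubstituted alkene is inert.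

Step 15
Reactants: 22 keto acid
Product: 23 2-(trimethylsilyl)ethyl 9-oxo-11,12,13,14,15,16-hexanorlabd-7-en-19-oate
Conditions: Me3SiCH2CH2OH, PPh3, DIAD, THF, 0 °C → rt
Reagents that add atoms: 2-(trimethylsilyl)ethanol, C[Si](C)(C)CCO
Why: In the Mitsunobu esterification the hindered carboxylate is the nucleophile and attacks the activated primary alcohol, so crowding at the acyl carbon does not matter; this ester is chosen because fluoride removes it at the end without touching an acetate.

Step 16
Reactants: 23 keto ester
Product: 24 2-(trimethylsilyl)ethyl 12,13,14,15,16-pentanorlabda-7,9(11)-dien-19-oate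
Conditions: Ph3PCH3Br, KOtBu, toluene, rt; then 23, 90 °C
Reagents that add atoms: methyltriphenylphosphonium bromide, C[P+](c1ccccc1)(c1ccccc1)c1ccccc1.[Br-]
Why: Wittig methylenation under forcing conditions; the ketone has no α-hydrogen on C10 and an sp2 carbon on its other side, so only C=O to C=CH2 conversion is expected, and the hindered ester without α-hydrogen is left alone.

Step 17
Reactants: 25 (R)-methylsuccinic acid
Product: 26 (R)-2-methylbutane-1,4-diol
Conditions: LiAlH4, THF, reflux
Reagents that add atoms: none
Why: LiAlH4 reduces both carboxyl groups and the stereocentre, which becomes C13, is not affected (hydride reduction of a diacid).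

Step 18
Reactants: 26 diol
Product: 27 (R)-1,4-dibromo-2-methylbutane
Conditions: 48% aq. HBr, H2SO4, reflux
Reagents that add atoms: hydrogen bromide, Br
Why: Bromide displaces both protonated primary hydroxyl groups by SN2 (any cyclic ether formed on the way is reopened under the same conditions); the stereogenic carbon is not a reacting centre.

Step 19
Reactants: 27 dibromide
Product: 28 (R)-4-bromo-3-methylbutyl acetate
Conditions: KOAc (0.9 equiv), DMF, 40 °C
Reagents that add atoms: potassium acetate, CC(=O)[O-].[K+]
Why: SN2 displacement by acetate is expected to be much faster at the unbranched primary carbon than at the β-branched one, so the acetate should go to the future C15 and the bromide stay on the future C12; a non-basic nucleophile avoids elimination.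

Step 20
Reactants: 24 diene ester; 28 bromo acetate
Product: 30 2-(trimethylsilyl)ethyl (13S)-15-acetoxylabd-7-en-19-oate, via C11 alkylborane 29 (not isolated)
Conditions: 9-BBN, THF, rt → 50 °C; then 28, Pd(OAc)2, PCy3, K3PO4·H2O, THF, rt → 40 °C
Reagents that add atoms: none
Why: 9-BBN adds to the terminal exocyclic alkene of the diene from the α face, opposite the axial C10 methyl, so C9 receives its hydrogen α and the CH2B group is equatorial (sets C9); the alkylborane then undergoes alkyl–alkyl Suzuki–Miyaura coupling with the primary bromide, PCy3-ligated zerovalent palladium inserting into the C–Br bond and transmetalating faster than β-hydride elimination.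

Step 21
Reactants: 30 labd-7-ene
Product: 31 2-(trimethylsilyl)ethyl (13S)-15-acetoxy-17-hydroxylabd-7-en-19-oate
Conditions: SeO2 (0.5 equiv), t-BuOOH, CH2Cl2, rt
Reagents that add atoms: selenium dioxide, O=[Se]=O (delivers the oxygen); tert-butyl hydroperoxide, CC(C)(C)OO (reoxidises selenium)
Why: Riley allylic oxidation: the ene reaction at the more substituted alkene carbon takes hydrogen from the C17 methyl in preference to the hindered C9 methine (the α-pinene to myrtenol pattern) and the [2,3]-shift returns the C7=C8 alkene with oxygen on C17; the hydroperoxide keeps selenium turning over and limits over-oxidation to the enal.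

Step 22
Reactants: 31 allylic alcohol
Product: 34 2-(trimethylsilyl)ethyl (13S)-15-acetoxylabd-8(17)-en-19-oate, via sulfonylhydrazine adduct 32 (not isolated), via allylic diazene 33 (not isolated)
Conditions: 2-O2NC6H4SO2NHNH2, PPh3, DEAD, THF, −30 °C → rt
Reagents that add atoms: none
Why: Mitsunobu displacement of the primary allylic alcohol by the sulfonylhydrazide, loss of the sulfinic acid on warming and sigmatropic loss of N2 from the allylic diazene deliver hydrogen to C7 and move the alkene to C8=C17 with full regiocontrol (reductive allylic transposition); the neutral conditions spare both esters.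

Step 23
Reactants: 34 silylethyl ester
Product: 35 (13S)-15-acetoxylabd-8(17)-en-19-oic acid (CNP0401865.2)
Conditions: (Me2N)3S+ Me3SiF2− (TASF), DMF, 0 °C → rt; then dilute HCl to pH 4
Reagents that add atoms: none
Why: Fluoride attacks silicon and the β-silylethyl ester fragments to ethylene, Me3SiF and the carboxylate whatever the hindrance at C19; the anhydrous fluoride source should leave the primary acetate and the exocyclic alkene intact (fluoride-induced ester cleavage).

**Compound list**
1 | (R)-carvone | CC1=CC[C@H](CC1=O)C(C)=C | starting material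
2 | iodomethane | CI | starting material
3 | lithium dienolate of 1, deprotonated at C6 (not isolated) | CC1=CC[C@@H](C(C)=C)C=C1[O-].[Li+] | intermediate
4 | trans-6-methylcarvone, (5R,6S)-2,6-dimethyl-5-(prop-1-en-2-yl)cyclohex-2-en-1-one (6-epimer carried along) | CC1=CC[C@@H](C(C)=C)[C@H](C)C1=O | intermediate
5 | tert-butyl bromoacetate | CC(C)(C)OC(=O)CBr | starting material
6 | lithium enolate of 4 (not isolated) | CC1=CC[C@@H](C(C)=C)C(C)=C1[O-].[Li+] | intermediate
7 | tert-butyl 2-[(1S,6S)-1,3-dimethyl-2-oxo-6-(prop-1-en-2-yl)cyclohex-3-en-1-yl]acetate | CC1=CC[C@@H](C(C)=C)[C@](C)(CC(=O)OC(C)(C)C)C1=O | intermediate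
8 | tert-butyl 2-[(1S,2S,6S)-2-hydroxy-1,3-dimethyl-6-(prop-1-en-2-yl)cyclohex-3-en-1-yl]acetate | CC1=CC[C@@H](C(C)=C)[C@](C)(CC(=O)OC(C)(C)C)[C@H]1O | intermediate
9 | tert-butyl 2-[(1S,2S,6S)-2-[(tert-butyldimethylsilyl)oxy]-1,3-dimethyl-6-(prop-1-en-2-yl)cyclohex-3-en-1-yl]acetate | CC1=CC[C@@H](C(C)=C)[C@](C)(CC(=O)OC(C)(C)C)[C@H]1O[Si](C)(C)C(C)(C)C | intermediate
10 | 2-[(1S,2S,6S)-2-[(tert-butyldimethylsilyl)oxy]-1,3-dimethyl-6-(prop-1-en-2-yl)cyclohex-3-en-1-yl]ethan-1-ol | CC1=CC[C@@H](C(C)=C)[C@](C)(CCO)[C@H]1O[Si](C)(C)C(C)(C)C | intermediate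
11 | 2-[(1S,2S,6S)-2-[(tert-butyldimethylsilyl)oxy]-1,3-dimethyl-6-(prop-1-en-2-yl)cyclohex-3-en-1-yl]acetaldehyde (key-step precursor) | CC1=CC[C@@H](C(C)=C)[C@](C)(CC=O)[C@H]1O[Si](C)(C)C(C)(C)C | intermediate
12 | 9β-[(tert-butyldimethylsilyl)oxy]-11,12,13,14,15,16,18-heptanorlabda-4(19),7-dien-2β-ol (key-step product) | CC1=CC[C@@H]2[C@](C)(C[C@H](O)CC2=C)[C@H]1O[Si](C)(C)C(C)(C)C | intermediate
13 | sodium O-alkyl dithiocarbonate of 12 (not isolated) | CC1=CC[C@@H]2[C@](C)(C[C@H](OC(=S)[S-])CC2=C)[C@H]1O[Si](C)(C)C(C)(C)C.[Na+] | intermediate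
14 | O-alkyl S-methyl dithiocarbonate (xanthate) of 12 | CC1=CC[C@@H]2[C@](C)(C[C@H](OC(=S)SC)CC2=C)[C@H]1O[Si](C)(C)C(C)(C)C | intermediate
15 | 9β-[(tert-butyldimethylsilyl)oxy]-11,12,13,14,15,16,18-heptanorlabda-4(19),7-diene | CC1=CC[C@@H]2[C@](C)(CCCC2=C)[C@H]1O[Si](C)(C)C(C)(C)C | intermediate
16 | C19 B-alkyl-9-BBN adduct of 15 (not isolated) | CC1=CC[C@@H]2[C@](C)(CCC[C@@H]2CB2C3CCCC2CCC3)[C@H]1O[Si](C)(C)C(C)(C)C | intermediate
17 | 9β-[(tert-butyldimethylsilyl)oxy]-11,12,13,14,15,16,18-heptanorlabd-7-en-19-ol (4α-H) | CC1=CC[C@@H]2[C@](C)(CCC[C@@H]2CO)[C@H]1O[Si](C)(C)C(C)(C)C | intermediate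
18 | 9β-[(tert-butyldimethylsilyl)oxy]-11,12,13,14,15,16,18-heptanorlabd-7-en-19-al (4α-H) | CC1=CC[C@@H]2[C@](C)(CCC[C@@H]2C=O)[C@H]1O[Si](C)(C)C(C)(C)C | intermediate
19 | potassium enolate of 18 (not isolated) | CC1=CC[C@@H]2[C@](C)(CCCC2=C[O-])[C@H]1O[Si](C)(C)C(C)(C)C.[K+] | intermediate
20 | 9β-[(tert-butyldimethylsilyl)oxy]-11,12,13,14,15,16-hexanorlabd-7-en-19-al | CC1=CC[C@@H]2[C@](C)(CCC[C@]2(C)C=O)[C@H]1O[Si](C)(C)C(C)(C)C | intermediate
21 | 9β-hydroxy-11,12,13,14,15,16-hexanorlabd-7-en-19-al | CC1=CC[C@@H]2[C@](C)(CCC[C@]2(C)C=O)[C@H]1O | intermediate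
22 | 9-oxo-11,12,13,14,15,16-hexanorlabd-7-en-19-oic acid | CC1=CC[C@@H]2[C@](C)(CCC[C@]2(C)C(=O)O)C1=O | intermediate
23 | 2-(trimethylsilyl)ethyl 9-oxo-11,12,13,14,15,16-hexanorlabd-7-en-19-oate | CC1=CC[C@@H]2[C@](C)(CCC[C@]2(C)C(=O)OCC[Si](C)(C)C)C1=O | intermediate
24 | 2-(trimethylsilyl)ethyl 12,13,14,15,16-pentanorlabda-7,9(11)-dien-19-oate | CC1=CC[C@@H]2[C@](C)(CCC[C@]2(C)C(=O)OCC[Si](C)(C)C)C1=C | intermediate
25 | (R)-methylsuccinic acid | C[C@H](CC(=O)O)C(=O)O | starting material
26 | (R)-2-methylbutane-1,4-diol | OC[C@H](C)CCO | intermediate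
27 | (R)-1,4-dibromo-2-methylbutane | BrC[C@H](C)CCBr | intermediate
28 | (R)-4-bromo-3-methylbutyl acetate | BrC[C@H](C)CCOC(C)=O | intermediate
29 | C11 B-alkyl-9-BBN adduct of 24 (not isolated) | CC1=CC[C@@H]2[C@](C)(CCC[C@]2(C)C(=O)OCC[Si](C)(C)C)[C@H]1CB1C2CCCC1CCC2 | intermediate
30 | 2-(trimethylsilyl)ethyl (13S)-15-acetoxylabd-7-en-19-oate | CC1=CC[C@@H]2[C@](C)(CCC[C@]2(C)C(=O)OCC[Si](C)(C)C)[C@H]1CC[C@H](C)CCOC(C)=O | intermediate
31 | 2-(trimethylsilyl)ethyl (13S)-15-acetoxy-17-hydroxylabd-7-en-19-oate | OCC1=CC[C@@H]2[C@](C)(CCC[C@]2(C)C(=O)OCC[Si](C)(C)C)[C@H]1CC[C@H](C)CCOC(C)=O | intermediate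
32 | N-(C17-allyl)-N-(2-nitrophenylsulfonyl)hydrazine adduct of 31 (not isolated) | NN(CC1=CC[C@@H]2[C@](C)(CCC[C@]2(C)C(=O)OCC[Si](C)(C)C)[C@H]1CC[C@H](C)CCOC(C)=O)S(=O)(=O)c1ccccc1[N+](=O)[O-] | intermediate
33 | C17 allylic diazene (not isolated) | N=NCC1=CC[C@@H]2[C@](C)(CCC[C@]2(C)C(=O)OCC[Si](C)(C)C)[C@H]1CC[C@H](C)CCOC(C)=O | intermediate
34 | 2-(trimethylsilyl)ethyl (13S)-15-acetoxylabd-8(17)-en-19-oate | C=C1CC[C@@H]2[C@](C)(CCC[C@]2(C)C(=O)OCC[Si](C)(C)C)[C@H]1CC[C@H](C)CCOC(C)=O | intermediate
35 | (13S)-15-acetoxylabd-8(17)-en-19-oic acid, (4S,5R,9S,10R,13S), CNP0401865.2 | C=C1CC[C@@H]2[C@](C)(CCC[C@]2(C)C(=O)O)[C@H]1CC[C@H](C)CCOC(C)=O | target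

**Step count**
Total steps: 23. Longest linear sequence: 20 (steps 1–16 and 20–23); steps 17–19 make the side-chain bromide.

**Steps most likely to fail**

Step 7 (carbonyl-ene). The closure may leave the concerted pathway: a stepwise cationic course would allow proton loss toward the ring or chloride capture, and the axial oxygen meets the C10 methyl in the transition state, which may slow the reaction. The fallback makes the same C2–C3 bond by an intramolecular Nozaki–Hiyama allylation, where the allyl metal and not a proton transfer fixes the alkene position. It sets out from keto ester 7. Ene-type chlorination with Ca(OCl)2 and CO2 should touch only the isopropenyl group, because the enone alkene is deactivated, and give the allylic chloride keto ester F1. Luche reduction would give the chloro alcohol F2, silylation the silyl ether F3, i-Bu2AlH reduction (which spares the allylic chloride) the primary alcohol F4, and Dess–Martin oxidation the chloro aldehyde F5. CrCl2 with catalytic NaI in THF/DMF would then form the allylchromium species, which adds to the aldehyde through its γ-carbon and returns the route at 12.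

Step 20 (hydroboration and alkyl–alkyl Suzuki coupling). Oxidative addition into the β-branched bromide and transmetalation of the β-branched alkylborane may both be slow, so that β-hydride elimination and protodeboronation take over. The fallback joins C11 and C12 by a copper-catalysed coupling of an alkylmagnesium reagent with an alkyl iodide. It sets out from diene 24: hydroboration with 9-BBN and oxidation (NaOH, H2O2) would give the C11 alcohol F6, and I2, PPh3 and imidazole the primary iodide F7. Since an organomagnesium reagent does not tolerate an acetate, the side chain would be carried as a PMB ether: dibromide 27 with sodium 4-methoxybenzyl oxide would give the bromo ether F8, and Mg in THF its alkylmagnesium bromide F9. Coupling of F9 with F7 under Li2CuCl4 catalysis (THF, −20 → 0 °C) would give the PMB ether F10, DDQ the C15 alcohol F11, and Ac2O in pyridine would return the route at 30.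

Step 21 (allylic oxidation). Site selectivity may be poor (attack at C6 or at the C9 methine instead of C17), and the alcohol may be over-oxidised to the enal. The fallback puts oxygen on C17 by epoxide isomerisation and allylic alcohol transposition. It sets out from 30: mCPBA with NaHCO3 should give the 7α,8α-epoxide F12. Cp2TiCl (from Cp2TiCl2 and Mn, THF) opens it at the tertiary carbon and removes a methyl hydrogen, which tolerates both esters and should give the 7α-hydroxy-8(17)-ene F13. Catalytic Ph3SiOReO3 (Et2O, −50 → 0 °C) would then shift the hydroxyl to C17 and the alkene back into the ring, toward the more substituted alkene, and return the route at 31.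

**Further compounds**
F1 | step 7 | tert-butyl 2-[(1S,6R)-6-(3-chloroprop-1-en-2-yl)-1,3-dimethyl-2-oxocyclohex-3-en-1-yl]acetate | CC1=CC[C@@H](C(CCl)=C)[C@](C)(CC(=O)OC(C)(C)C)C1=O
F2 | step 7 | 9β-alcohol of F1 | CC1=CC[C@@H](C(CCl)=C)[C@](C)(CC(=O)OC(C)(C)C)[C@H]1O
F3 | step 7 | tert-butyldimethylsilyl ether of F2 | CC1=CC[C@@H](C(CCl)=C)[C@](C)(CC(=O)OC(C)(C)C)[C@H]1O[Si](C)(C)C(C)(C)C
F4 | step 7 | primary alcohol from F3 | CC1=CC[C@@H](C(CCl)=C)[C@](C)(CCO)[C@H]1O[Si](C)(C)C(C)(C)C
F5 | step 7 | chloro aldehyde from F4 | CC1=CC[C@@H](C(CCl)=C)[C@](C)(CC=O)[C@H]1O[Si](C)(C)C(C)(C)C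
F6 | step 20 | 2-(trimethylsilyl)ethyl 11-hydroxy-12,13,14,15,16-pentanorlabd-7-en-19-oate | CC1=CC[C@@H]2[C@](C)(CCC[C@]2(C)C(=O)OCC[Si](C)(C)C)[C@H]1CO
F7 | step 20 | 2-(trimethylsilyl)ethyl 11-iodo-12,13,14,15,16-pentanorlabd-7-en-19-oate | CC1=CC[C@@H]2[C@](C)(CCC[C@]2(C)C(=O)OCC[Si](C)(C)C)[C@H]1CI
F8 | step 20 | (R)-1-[(4-bromo-3-methylbutoxy)methyl]-4-methoxybenzene | BrC[C@H](C)CCOCc1ccc(OC)cc1
F9 | step 20 | alkylmagnesium bromide from F8 | Br[Mg]C[C@H](C)CCOCc1ccc(OC)cc1
F10 | step 20 | 2-(trimethylsilyl)ethyl (13S)-15-(4-methoxybenzyloxy)labd-7-en-19-oate | CC1=CC[C@@H]2[C@](C)(CCC[C@]2(C)C(=O)OCC[Si](C)(C)C)[C@H]1CC[C@H](C)CCOCc1ccc(OC)cc1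
F11 | step 20 | 2-(trimethylsilyl)ethyl (13S)-15-hydroxylabd-7-en-19-oate | CC1=CC[C@@H]2[C@](C)(CCC[C@]2(C)C(=O)OCC[Si](C)(C)C)[C@H]1CC[C@H](C)CCO
F12 | step 21 | 2-(trimethylsilyl)ethyl (13S)-15-acetoxy-7α,8α-epoxylabdan-19-oate | C[C@@]12O[C@@H]1C[C@@H]3[C@](C)(CCC[C@]3(C)C(=O)OCC[Si](C)(C)C)[C@H]2CC[C@H](C)CCOC(C)=O
F13 | step 21 | 2-(trimethylsilyl)ethyl (13S)-15-acetoxy-7α-hydroxylabd-8(17)-en-19-oate | C=C1[C@H](O)C[C@@H]2[C@](C)(CCC[C@]2(C)C(=O)OCC[Si](C)(C)C)[C@H]1CC[C@H](C)CCOC(C)=O
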